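A charge of 11 mM of starting material is small beside 22.7 mM, the reciprocal of the coupling's equilibrium constant K, so I expected the coupling to stop part-way.

| flask | starting material | partner | remark | time |
|---|---|---|---|---|
| theta | 11 mM | 1.30 equiv | one stirred flow tank at steady state, fed with the mixture as stated, mean residence time 2.0 min |  |
| epsilon | 11 mM | 1.30 equiv | everything together in a closed stirred flask, run for 2.0 min | 2.0 min |
| eta | 11 mM (fed, over 1.60 min) | 1.30 equiv | all but starting material at the start; starting material goes in evenly over 1.60 min, the run ends at 2.0 min | 2.0 min |
| beta | 11 mM | 1.30 equiv (fed, over 1.60 min) | a stirred flask in which partner is dosed at a steady rate over 1.60 min without added volume, worked up at 2.0 min | 2.0 min |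

    open intermediate + second intermediate ⇌ target (K1 = 44 L mol⁻¹, k1 = 0.53 L mol⁻¹ s⁻¹)
    second intermediate → side product (k2 = 0.0017 s⁻¹)
    partner → second intermediate (k3 = 0.053 s⁻¹)
    starting material → open intermediate (k4 = 0.056 s⁻¹)

* the set-up with the highest amount of target at the outlet or at the end, in percent of the starting material put in ("none" if the first two lie within 2 percentage points) (theta / epsilon / eta / beta / none)
* amount of target at the outlet or at the end, in percent of the starting material put in, theta
* amount of target at the outlet or at the end, in percent of the starting material put in, epsilon
* amount of target at the outlet or at the end, in percent of the starting material put in, eta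
* amount of target at the outlet or at the end, in percent of the starting material put in, beta

- the stated concentrations are those of everything mixed, before any reaction; amounts are the same in each set-up
- the feed brings no volume worth counting
- run time (epsilon): 2.0 min

I began with epsilon. The half-lives of the two feeding steps, 0.22 min and 0.21 min, are short beside the run, so I treated both charges as intermediates after a lag L. I took L as the sum of the reciprocals of the two feeding constants, less the reciprocal of their sum:

L = 27.6 s

Let a be the starting material charge, b = 14.3 mM the partner charge, and k the coupling rate constant. I set the side path aside for this reckoning, as a simplification. The ceiling x, the target at equilibrium, then follows: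

x = K(a−x)(b−x), so x = 3.54 mM, or 32.2% of the charge

I reached the target at the end of the run by two ways. First I froze the free second intermediate at b−x, which makes the coupling pseudo-first-order:

μ = k(b−x) + k/K = 0.01775 s⁻¹, giving 25.9%

Then I let both intermediates move:

λ = k(a+b−2x) + k/K = 0.02171 s⁻¹, giving 27.8%

Here λ is the settling constant, the relaxation rate at which the gap to the ceiling closes. The two ways part by 1.9 percentage points, and the first one cheats. Each coupling removes one of each intermediate, so λ holds a term k(a−x) = 0.003956 s⁻¹ that μ lacks. I committed to 27.8%, less an amount for the side path that I did not reckon.

In eta and beta, dosing delays the mean arrival by half the dosing time, so the same λ gives 19.9%, less than epsilon. I did not reckon theta.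

The forecast named epsilon, with 16.3% for theta, 25% for epsilon, 18% for eta and 19.5% for beta, because “the set-up that builds both intermediates earliest wins”.

The simulation gave epsilon as best, at 25.4%, against 16.2% in theta, 18.5% in eta and 19.4% in beta. With the path from second intermediate to side product struck out, epsilon gave 27.7%. A neighbour of epsilon charged with 0.780 equiv of partner has a ceiling of 2.36 mM and a settling constant of 0.01992 s⁻¹, lower than the 0.0217 s⁻¹ of epsilon. These reckon to 18.1% with the side path set aside, and that neighbour flask gave 16.4%.

(The constants used here were drawn at random within sensible limits; the run is a simulation.)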